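**Retrosynthetic overview**
- Euchrenone a3 comes from its B-ring MOM ether, and that from a 2',4',6'-trihydroxy-3',5'-diprenylchalcone by an enantioselective oxa-Michael addition that closes ring C and sets C2. The two ortho hydroxyls of ring A are equivalent, so only the 6,8-diprenyl flavanone can form.
- The strategy rests on ring A (C4a, C5, C6, C7, C8, C8a) with the C4 carbonyl on C4a. It is a C-acylphloroglucinol with oxygens on C5, C7 and C8a, i.e. a folded 3,5,7-triketo ester whose prenylated C6 and C8 were chain methines. The chalcone therefore comes from a 2,4-diprenyl-3,5,7-triketo ester by intramolecular Claisen condensation (C4a–C8a bond).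
- The triketo ester comes from the trianion of methyl 2,4-diprenyl-3,5-dioxohexanoate and the Weinreb amide of the chromene cinnamic acid (bond between chain C6 and C7).
- The diketo ester comes from methyl acetoacetate by γ-prenylation, α-prenylation and γ-acetylation. The Weinreb amide comes from resorcinol by chromene annulation, ortho-formylation, MOM protection and Horner–Wadsworth–Emmons olefination.
- Ring order: pyran ring of the chromene (step 4), ring A (step 9), ring C (step 10); ring B is carried from resorcinol.

Key step: step 9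

For the catalyst of step 10, the pseudo-enantiomer that delivers the (2S) configuration is meant; an analytical run shows the sense of induction.

**Route**

Step 1
Reactants: 1 methyl acetoacetate; 2 1-bromo-3-methylbut-2-ene
Product: 3 methyl 7-methyl-3-oxooct-6-enoate
Conditions: NaH, THF, 0 °C; n-BuLi, 0 °C; then 2, 0 °C to rt; aq. HCl
Reagents that add atoms: none
Why: Weiler dianion alkylation, in which the γ-carbanion of the acetoacetate dianion is the more basic and more nucleophilic site and displaces bromide from the primary allylic halide (SN2), leaving C2 untouched.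

Step 2
Reactants: 3 methyl 7-methyl-3-oxooct-6-enoate; 2 1-bromo-3-methylbut-2-ene
Product: 4 methyl 7-methyl-2-(3-methylbut-2-enyl)-3-oxooct-6-enoate (racemic)
Conditions: K2CO3, 2 (1.0 equiv), acetone, reflux
Reagents that add atoms: none
Why: Enolate C-alkylation of the β-keto ester at C2 with one equivalent of the allylic bromide; the new C2 stereocenter is racemic and is erased when ring A aromatises.

Step 3
Reactants: 4 methyl 7-methyl-2-(3-methylbut-2-enyl)-3-oxooct-6-enoate; 5 N-methoxy-N-methylacetamide
Product: 6 methyl 2,4-bis(3-methylbut-2-enyl)-3,5-dioxohexanoate (epimer and enol mixture)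
Conditions: LiN(i-Pr)2 (2.2 equiv), THF, −78 to 0 °C; then 5, −78 to 0 °C; cold aq. HCl
Reagents that add atoms: none
Why: γ-Acylation of a β-keto ester dianion (Huckin–Weiler type), in which the second deprotonation can only occur at C4 and the chelated tetrahedral adduct of the Weinreb amide survives until work-up, so the diketone is never exposed to base; the C2 and C4 centres are uncontrolled and later erased.

Step 4
Reactants: 7 resorcinol; 8 3-methylbut-2-enal
Product: 9 2,2-dimethyl-2H-chromen-7-ol
Conditions: pyridine, 140 °C (sealed vessel), 7 in excess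
Reagents that add atoms: none
Why: Pyridine-mediated chromenylation, in which aldol-type attack of resorcinol C4 on the enal, loss of water to an ortho-quinone methide and oxa-6π electrocyclisation give the 2,2-dimethylchromene; excess resorcinol holds back double annulation and the minor 5-hydroxy isomer is removed by chromatography.

Step 5
Reactants: 9 2,2-dimethyl-2H-chromen-7-ol
Product: 10 7-hydroxy-2,2-dimethyl-2H-chromene-6-carbaldehyde
Conditions: MgCl2, Et3N, (CH2O)n, MeCN, reflux; aq. HCl
Reagents that add atoms: paraformaldehyde (as formaldehyde), C=O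
Why: Casnati–Skattebøl ortho-formylation through the magnesium phenoxide places the formyl group only ortho to the hydroxyl and should prefer C6, which is para to the ring oxygen and less hindered than C8 between two oxygens.

Step 6
Reactants: 10 7-hydroxy-2,2-dimethyl-2H-chromene-6-carbaldehyde
Product: 11 7-(methoxymethoxy)-2,2-dimethyl-2H-chromene-6-carbaldehyde
Conditions: MOMCl, i-Pr2NEt, CH2Cl2, 0 °C to reflux
Reagents that add atoms: chloromethyl methyl ether, COCCl
Why: Williamson-type O-alkylation of the phenol with the reactive α-chloro ether gives a base-stable acetal that should withstand the polyanion and methoxide steps.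

Step 7
Reactants: 11 7-(methoxymethoxy)-2,2-dimethyl-2H-chromene-6-carbaldehyde; 12 diethyl {2-[methoxy(methyl)amino]-2-oxoethyl}phosphonate
Product: 13 (E)-N-methoxy-N-methyl-3-[7-(methoxymethoxy)-2,2-dimethyl-2H-chromen-6-yl]prop-2-enamide
Conditions: NaH, THF, 0 °C to rt
Reagents that add atoms: none
Why: Horner–Wadsworth–Emmons olefination of a non-enolisable aldehyde with an amide-stabilised phosphonate anion should give the (E)-alkene.

Step 8
Reactants: 6 methyl 2,4-bis(3-methylbut-2-enyl)-3,5-dioxohexanoate; 13 (E)-N-methoxy-N-methyl-3-[7-(methoxymethoxy)-2,2-dimethyl-2H-chromen-6-yl]prop-2-enamide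
Product: 14 methyl (E)-9-[7-(methoxymethoxy)-2,2-dimethyl-2H-chromen-6-yl]-2,4-bis(3-methylbut-2-enyl)-3,5,7-trioxonon-8-enoate (epimer and enol mixture)
Conditions: LiN(i-Pr)2 (3.1 equiv per 6), THF, 0 °C; then 13, −78 to 0 °C; cold aq. HCl; used without storage
Reagents that add atoms: none
Why: Harris-type polyanion acylation, in which the terminal methyl carbanion of the trianion (last formed, most basic) adds 1,2 to the Weinreb amide, whose chelated adduct prevents over-reaction, while the electron-rich aryl group and amide conjugation disfavour 1,4-addition; all isomers of the product converge in step 9.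

Step 9
Reactants: 14 methyl (E)-9-[7-(methoxymethoxy)-2,2-dimethyl-2H-chromen-6-yl]-2,4-bis(3-methylbut-2-enyl)-3,5,7-trioxonon-8-enoate
Product: 15 (E)-3-[7-(methoxymethoxy)-2,2-dimethyl-2H-chromen-6-yl]-1-[2,4,6-trihydroxy-3,5-bis(3-methylbut-2-enyl)phenyl]prop-2-en-1-one
Conditions: Mg(OMe)2 (excess), MeOH, reflux; then cold aq. HCl to pH 3, rapid extraction
Reagents that add atoms: none
Why: Mg(OMe)2 removes the most acidic proton, at the unsubstituted C6 methylene between the C5 and C7 carbonyls, and the magnesium-chelated carbanion adds to the ester carbonyl C1, expels methoxide, and the resulting 2-acylcyclohexane-1,3,5-trione enolises three times to the acylphloroglucinol, which as its magnesium phenoxide cannot revert. The closest known reaction is the base-induced Claisen-type cyclisation of 3,5,7-triketo esters to acylphloroglucinols, including styryl ketones that give chalcones. Ring A closes by a 6-exo-trig acyl substitution that forms the C4a–C8a bond; no stereocenter is made and those at chain C2 and C4 are erased. The selectivity needed is Claisen over aldol folding: the prenyl on C2 would make an aldol adduct at C7 quaternary and unable to aromatise, so that path stays reversible, and C7 is held as part of a diketonate and is not electrophilic. Lactonisation to a 4-hydroxy-2-pyranone is reversed by Mg(OMe)2 in MeOH, and conjugate addition to the enone is disfavoured because the enone belongs to the C5–C7 diketonate and carries an electron-rich aryl group. Cold acidification and fast extraction should keep the chalcone from closing to racemic flavanone.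

Step 10
Reactants: 15 (E)-3-[7-(methoxymethoxy)-2,2-dimethyl-2H-chromen-6-yl]-1-[2,4,6-trihydroxy-3,5-bis(3-methylbut-2-enyl)phenyl]prop-2-en-1-one
Product: 16 (2S)-5,7-dihydroxy-2-[7-(methoxymethoxy)-2,2-dimethyl-2H-chromen-6-yl]-6,8-bis(3-methylbut-2-enyl)-2,3-dihydro-4H-chromen-4-one
Conditions: N-[3,5-bis(trifluoromethyl)phenyl]thiourea of 9-amino-9-deoxy-epi-quinine or 9-amino-9-deoxy-epi-quinidine (10 mol%; the pseudo-enantiomer that gives 16), toluene, −20 °C
Reagents that add atoms: none
Why: Bifunctional cinchona-thiourea-catalysed intramolecular oxa-Michael addition of a 2'-hydroxychalcone (6-endo-trig closure of ring C), in which the quinuclidine nitrogen activates the phenol while the thiourea binds the enone carbonyl, the catalyst selects the face of the β-carbon and so sets C2 as S, and the equivalence of the two ortho hydroxyls allows only one constitution.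

Step 11
Reactants: 16 (2S)-5,7-dihydroxy-2-[7-(methoxymethoxy)-2,2-dimethyl-2H-chromen-6-yl]-6,8-bis(3-methylbut-2-enyl)-2,3-dihydro-4H-chromen-4-one
Product: 17 euchrenone a3, (2S)-5,7-dihydroxy-2-(7-hydroxy-2,2-dimethyl-2H-chromen-6-yl)-6,8-bis(3-methylbut-2-enyl)-2,3-dihydro-4H-chromen-4-one
Conditions: HCl (1.25 M in MeOH), MeOH, 0 °C to rt
Reagents that add atoms: none
Why: Acid-catalysed transacetalisation of the aryl MOM ether to dimethoxymethane; dilute acid at or below room temperature should spare the prenyl groups, the chromene and the C2 stereocenter, since flavanone racemisation runs through base-promoted retro-oxa-Michael opening.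

**Compound list**

1 | methyl acetoacetate | COC(=O)CC(C)=O | starting material
2 | 1-bromo-3-methylbut-2-ene | CC(C)=CCBr | starting material
3 | methyl 7-methyl-3-oxooct-6-enoate | COC(=O)CC(=O)CCC=C(C)C | intermediate
4 | methyl 7-methyl-2-(3-methylbut-2-enyl)-3-oxooct-6-enoate (racemic) | COC(=O)C(CC=C(C)C)C(=O)CCC=C(C)C | intermediate
5 | N-methoxy-N-methylacetamide | CC(=O)N(C)OC | starting material
6 | methyl 2,4-bis(3-methylbut-2-enyl)-3,5-dioxohexanoate (epimer mixture) | COC(=O)C(CC=C(C)C)C(=O)C(CC=C(C)C)C(C)=O | intermediate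
7 | resorcinol | Oc1cccc(O)c1 | starting material
8 | 3-methylbut-2-enal | CC(C)=CC=O | starting material
9 | 2,2-dimethyl-2H-chromen-7-ol | CC1(C)C=Cc2ccc(O)cc2O1 | intermediate
10 | 7-hydroxy-2,2-dimethyl-2H-chromene-6-carbaldehyde | CC1(C)C=Cc2cc(C=O)c(O)cc2O1 | intermediate
11 | 7-(methoxymethoxy)-2,2-dimethyl-2H-chromene-6-carbaldehyde | CC1(C)C=Cc2cc(C=O)c(OCOC)cc2O1 | intermediate
12 | diethyl {2-[methoxy(methyl)amino]-2-oxoethyl}phosphonate | CCOP(=O)(OCC)CC(=O)N(C)OC | starting material
13 | (E)-N-methoxy-N-methyl-3-[7-(methoxymethoxy)-2,2-dimethyl-2H-chromen-6-yl]prop-2-enamide | CON(C)C(=O)/C=C/c1cc2c(cc1OCOC)OC(C)(C)C=C2 | intermediate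
14 | methyl (E)-9-[7-(methoxymethoxy)-2,2-dimethyl-2H-chromen-6-yl]-2,4-bis(3-methylbut-2-enyl)-3,5,7-trioxonon-8-enoate (epimer and enol mixture) | COC(=O)C(CC=C(C)C)C(=O)C(CC=C(C)C)C(=O)CC(=O)/C=C/c1cc2c(cc1OCOC)OC(C)(C)C=C2 | intermediate
15 | (E)-3-[7-(methoxymethoxy)-2,2-dimethyl-2H-chromen-6-yl]-1-[2,4,6-trihydroxy-3,5-bis(3-methylbut-2-enyl)phenyl]prop-2-en-1-one | CC(C)=CCc1c(O)c(CC=C(C)C)c(O)c(C(=O)/C=C/c2cc3c(cc2OCOC)OC(C)(C)C=C3)c1O | intermediate
16 | (2S)-5,7-dihydroxy-2-[7-(methoxymethoxy)-2,2-dimethyl-2H-chromen-6-yl]-6,8-bis(3-methylbut-2-enyl)-2,3-dihydro-4H-chromen-4-one | CC(C)=CCc1c(O)c(CC=C(C)C)c2c(c1O)C(=O)C[C@@H](c1cc3c(cc1OCOC)OC(C)(C)C=C3)O2 | intermediate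
17 | euchrenone a3, (2S)-5,7-dihydroxy-2-(7-hydroxy-2,2-dimethyl-2H-chromen-6-yl)-6,8-bis(3-methylbut-2-enyl)-2,3-dihydro-4H-chromen-4-one | CC(C)=CCc1c(O)c(CC=C(C)C)c2c(c1O)C(=O)C[C@@H](c1cc3c(cc1O)OC(C)(C)C=C3)O2 | target

**Step count**

Total steps: 11. Longest linear sequence: 8 steps (steps 4, 5, 6, 7, 8, 9, 10, 11, from resorcinol).

**Steps most likely to fail**

Step 9. The folding may stall at lactonisation to the 2-pyranone, or divert into intramolecular conjugate addition of the C4 enolate to the enone or methoxide-induced retro-Claisen cleavage of the chain, instead of C-acylation at C6. Fallback: ring A is taken from a preformed aromatic ring, setting out from 2 and 11. Commercial 1-(2,4,6-trihydroxyphenyl)ethanone is C-prenylated twice with 2 (aq. KOH, 0 °C) to 1-[2,4,6-trihydroxy-3,5-bis(3-methylbut-2-enyl)phenyl]ethanone F1, which is separated from mono- and geminally diprenylated material. Claisen–Schmidt condensation of F1 with aldehyde 11 (concentrated KOH, EtOH–H2O, rt) should give chalcone 15, where the route is rejoined.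

Step 8. Trianion formation from the 2,4-dialkylated diketo ester may be incomplete, the polyanion may cyclise prematurely onto its own ester, or the carbanion may add in conjugate fashion to the enamide. Fallback: the diketo ester is masked as a pyranone, setting out from 6. Lactonisation of 6 (DBU, toluene, reflux) should give 4-hydroxy-6-methyl-3,5-bis(3-methylbut-2-enyl)-2H-pyran-2-one F2. Its dianion (LiN(i-Pr)2, 2.2 equiv, THF, −78 °C; hydroxyl then 6-methyl) is acylated with 13 to give 4-hydroxy-6-{(E)-4-[7-(methoxymethoxy)-2,2-dimethyl-2H-chromen-6-yl]-2-oxobut-3-enyl}-3,5-bis(3-methylbut-2-enyl)-2H-pyran-2-one F3. Mg(OMe)2 in MeOH opens the lactone of F3 to triketo ester 14, where the route is rejoined and continues in the same flask as in step 9.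

Step 10. Uncatalysed closure of the acidic trihydroxychalcone may outrun the catalyst-controlled pathway, and reversible ring opening may erode the enantiomeric purity. Fallback: resolution with recycling, setting out from 15. Closure without chiral control (NaOAc, EtOH, reflux) gives the racemic flavanone F4, 5,7-dihydroxy-2-[7-(methoxymethoxy)-2,2-dimethyl-2H-chromen-6-yl]-6,8-bis(3-methylbut-2-enyl)-2,3-dihydro-4H-chromen-4-one. Preparative HPLC on a cellulose tris(3,5-dimethylphenylcarbamate) stationary phase separates the enantiomers; the (2S) enantiomer is 16, where the route is rejoined. The (2R) enantiomer F5 is reopened to chalcone 15 with KOH in EtOH followed by cold acidification, and recycled.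

**Further compounds**

F1 | step 9 | 1-[2,4,6-trihydroxy-3,5-bis(3-methylbut-2-enyl)phenyl]ethanone | CC(=O)c1c(O)c(CC=C(C)C)c(O)c(CC=C(C)C)c1O
F2 | step 8 | 4-hydroxy-6-methyl-3,5-bis(3-methylbut-2-enyl)-2H-pyran-2-one | CC1=C(CC=C(C)C)C(O)=C(CC=C(C)C)C(=O)O1
F3 | step 8 | 4-hydroxy-6-{(E)-4-[7-(methoxymethoxy)-2,2-dimethyl-2H-chromen-6-yl]-2-oxobut-3-enyl}-3,5-bis(3-methylbut-2-enyl)-2H-pyran-2-one | O=C(CC1=C(CC=C(C)C)C(O)=C(CC=C(C)C)C(=O)O1)/C=C/c1cc2c(cc1OCOC)OC(C)(C)C=C2
F4 | step 10 | racemic 5,7-dihydroxy-2-[7-(methoxymethoxy)-2,2-dimethyl-2H-chromen-6-yl]-6,8-bis(3-methylbut-2-enyl)-2,3-dihydro-4H-chromen-4-one | CC(C)=CCc1c(O)c(CC=C(C)C)c2c(c1O)C(=O)CC(c1cc3c(cc1OCOC)OC(C)(C)C=C3)O2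
F5 | step 10 | (2R)-5,7-dihydroxy-2-[7-(methoxymethoxy)-2,2-dimethyl-2H-chromen-6-yl]-6,8-bis(3-methylbut-2-enyl)-2,3-dihydro-4H-chromen-4-one | CC(C)=CCc1c(O)c(CC=C(C)C)c2c(c1O)C(=O)C[C@H](c1cc3c(cc1OCOC)OC(C)(C)C=C3)O2
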